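**Plan**

- Retrosynthesis: cut C10–Br/C9–Cl (anti-addition of BrCl to a C9=C10 alkene), then the C9–CH3 and C1–CH3 bonds (couplings at enol triflates), then C4–Br/C3–O (anti-bromohydrin of a C1=C2–C3=C4 diene), and last the C5–C6 bond by a 1,2-shift that contracts ring A to a cyclopentanol.
- Enabling feature: the spiro atom C6 sits between C1 (ketone level) and the quaternary C5, and is 1,4 to C9 across ring B. Ring B is therefore a para-substituted phenol in disguise with C6 as its para carbon, which oxidation of the phenol makes electrophilic.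
- Forward: aryllithium + 2,2-dimethylcyclopentanone gives a cuparane-type aryl cyclopentanol; oxidative dearomatisation enlarges the five-membered ring to ring A and leaves ring B as a symmetric dienone. Ring A is then taken to the diene and the bromohydrin; ring B is desymmetrised, methylated and bromochlorinated.
- Stereochemistry: C3/C4 trans from anti-addition, absolute configuration from lipase resolution; C6 from catalyst-controlled reduction of one of two identical dienone arms; C9/C10 from anti-addition on the ring B face remote from C1.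

Key step: step 3

Atom labels used as locants in all names: ring A = C1(CH3)=C2–C3(OH)–C4(Br)–C5(CH3)2–C6; ring B = C6–C7–C8–C9(CH3)(Cl)–C10(Br)–C11; C6 is the spiro atom.
Remark: racemates with one stereocentre are written without configuration; racemate 12 is written as the pair of enantiomers.
Assumption: the lipase is taken to acylate the (3R,4R)-alcohol faster, and the copper catalyst with (S,S)-Ph-BPE is taken to reduce the C7=C8 arm; the mirror-image ligand is available if the sense is opposite.

**Step 1**
Reactants: 1 (4-bromophenoxy)(tert-butyl)dimethylsilane; 2 2,2-dimethylcyclopentan-1-one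
Product: 4 1-[4-(tert-butyldimethylsilyloxy)phenyl]-2,2-dimethylcyclopentan-1-ol (racemate), via aryllithium 3 (not isolated)
Conditions: n-BuLi, THF, −78 °C; then 2, −78 → 0 °C; aq. NH4Cl
Reagents that add atoms: none
Why: Bromine–lithium exchange gives the aryllithium, which adds 1,2 to the ketone (the classical entry to cuparane-type aryl cyclopentanols); the carbinol centre forms as a racemate and is destroyed in step 3.

**Step 2**
Reactants: 4 1-[4-(tert-butyldimethylsilyloxy)phenyl]-2,2-dimethylcyclopentan-1-ol
Product: 5 4-(1-hydroxy-2,2-dimethylcyclopentyl)phenol (racemate)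
Conditions: K2CO3 (cat.), MeOH, rt
Reagents that add atoms: none
Why: Carbonate-catalysed methanolysis cleaves the phenolic silyl ether selectively and leaves the tertiary alcohol untouched.

**Step 3**
Reactants: 5 4-(1-hydroxy-2,2-dimethylcyclopentyl)phenol
Product: 7 5,5-dimethylspiro[5.5]undeca-7,10-diene-1,9-dione, via aryloxyiodane 6 (not isolated)
Conditions: PhI(OAc)2, (CF3)2CHOH, 0 °C
Reagents that add atoms: none
Why: Ligand exchange of the phenol at trivalent iodine gives aryloxyiodane 6, and loss of iodobenzene and acetate leaves a phenoxenium ion whose positive charge sits on the para carbon C6; the adjacent C1–C5 bond of the cyclopentanol migrates to C6 while the carbinol oxygen becomes the C1 ketone. The closest known reaction type is the hypervalent-iodine oxidative dearomatisation of para-hydroxyphenyl carbinols with Wagner–Meerwein (semipinacol) transposition, ring-enlarging cases included. Ring A is not closed by cyclisation: it arises by one-carbon enlargement of the five-membered carbinol ring (C5 moves from C1 to C6), which also creates the spiro atom and the C5–C6 bond between two quaternary carbons; ring B is the former arene, now a cross-conjugated dienone. No stereocentre is set, because the two dienone arms are identical and C6 becomes stereogenic only in step 10. The selectivity needed is migration of the quaternary C5 and not of the methylene C2, which the higher migratory aptitude of the more substituted, more electron-rich carbon should secure. Capture of the cation by solvent is held back by the weakly nucleophilic, strongly ionising solvent and by the blocked para position.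

**Step 4**
Reactants: 7 5,5-dimethylspiro[5.5]undeca-7,10-diene-1,9-dione
Product: 8 5,5-dimethylspiro[5.5]undeca-2,7,10-triene-1,9-dione
Conditions: IBX, DMSO/PhF, 75 °C
Reagents that add atoms: none
Why: IBX dehydrogenates the C1 ketone through its only enol (toward C2, as C6 is quaternary) to the C2=C3 enone, while the ring B dienone has no enolisable hydrogen.

**Step 5**
Reactants: 8 5,5-dimethylspiro[5.5]undeca-2,7,10-triene-1,9-dione
Product: 10 5,5-dimethyl-9-oxospiro[5.5]undeca-1,3,7,10-tetraen-1-yl trifluoromethanesulfonate, via potassium dienolate 9 (not isolated)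
Conditions: KN(SiMe3)2, THF, −78 °C; PhNTf2, −78 → 0 °C; aq. NH4Cl
Reagents that add atoms: N-phenylbis(trifluoromethanesulfonimide) (O=S(=O)(N(c1ccccc1)S(=O)(=O)C(F)(F)F)C(F)(F)F)
Why: The ring A enone has no alpha-prime hydrogen, so the hindered amide removes the gamma hydrogen at C4, and O-sulfonylation of the extended dienolate gives the 1-triflyloxy-1,3-diene.

**Step 6**
Reactants: 10 5,5-dimethyl-9-oxospiro[5.5]undeca-1,3,7,10-tetraen-1-yl trifluoromethanesulfonate
Product: 11 1,5,5-trimethylspiro[5.5]undeca-1,3,7,10-tetraen-9-one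
Conditions: MeZnCl, Pd(PPh3)4 (cat.), THF, rt
Reagents that add atoms: methylzinc chloride (C[Zn]Cl)
Why: Negishi coupling of the dienyl triflate under zerovalent palladium installs the C1 methyl group; organozinc halides do not add to the dienone.

**Step 7**
Reactants: 11 1,5,5-trimethylspiro[5.5]undeca-1,3,7,10-tetraen-9-one
Product: 12 rac-(3S,4S)-4-bromo-3-hydroxy-1,5,5-trimethylspiro[5.5]undeca-1,7,10-trien-9-one (trans racemate)
Conditions: NBS, acetone/H2O, 0 °C
Reagents that add atoms: N-bromosuccinimide (O=C1CCC(=O)N1Br); water (O)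
Why: Br+ attacks the electron-rich ring A diene at its less substituted terminus C4 and water opens the bromonium at the allylic C3 from the opposite face (bromohydrin formation, as with 1,3-cyclohexadiene), so anti-addition fixes the trans C3–OH/C4–Br relation; capture at the hindered tertiary C1 is disfavoured and the electron-poor dienone is inert.

**Step 8**
Reactants: 12 rac-(3S,4S)-4-bromo-3-hydroxy-1,5,5-trimethylspiro[5.5]undeca-1,7,10-trien-9-one
Product: 13 (3S,4S)-4-bromo-3-hydroxy-1,5,5-trimethylspiro[5.5]undeca-1,7,10-trien-9-one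
Conditions: immobilised Candida antarctica lipase B, vinyl acetate, t-BuOMe, 30 °C, run past half conversion
Reagents that add atoms: none
Why: Enzymatic kinetic resolution by acyl transfer (well established for trans-2-bromocycloalkanols) should acetylate the (3R,4R)-enantiomer, with the CHBr side as the large group, and leave the (3S,4S)-alcohol; this sets the absolute configuration of C3 and C4, and the acetate can be returned to diene 11 by reductive elimination with zinc.

**Step 9**
Reactants: 13 (3S,4S)-4-bromo-3-hydroxy-1,5,5-trimethylspiro[5.5]undeca-1,7,10-trien-9-one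
Product: 14 (3S,4S)-4-bromo-3-[(tert-butyldimethylsilyl)oxy]-1,5,5-trimethylspiro[5.5]undeca-1,7,10-trien-9-one
Conditions: TBSOTf, 2,6-lutidine, CH2Cl2, −78 → 0 °C
Reagents that add atoms: tert-butyldimethylsilyl trifluoromethanesulfonate (CC(C)(C)[Si](C)(C)OS(=O)(=O)C(F)(F)F)
Why: Silylation with the silyl triflate and a hindered pyridine base protects the allylic alcohol without forming an alkoxide, so the trans-bromohydrin cannot close to the epoxide.

**Step 10**
Reactants: 14 (3S,4S)-4-bromo-3-[(tert-butyldimethylsilyl)oxy]-1,5,5-trimethylspiro[5.5]undeca-1,7,10-trien-9-one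
Product: 15 (3S,4S,6S)-4-bromo-3-[(tert-butyldimethylsilyl)oxy]-1,5,5-trimethylspiro[5.5]undeca-1,10-dien-9-one
Conditions: Cu(OAc)2 (cat.), (S,S)-Ph-BPE (cat.), (EtO)2MeSiH, t-BuOH, toluene, 0 °C
Reagents that add atoms: none
Why: Asymmetric conjugate reduction by a monovalent copper hydride with a chiral bisphosphine (the known desymmetrisation of 4,4-disubstituted cyclohexadienones) should reduce only the C7=C8 arm, the one on the ring A face of the C3 oxygen; this catalyst-controlled choice makes C6 stereogenic (S), and the ring A alkene and the hindered bromide are not touched.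

**Step 11**
Reactants: 15 (3S,4S,6S)-4-bromo-3-[(tert-butyldimethylsilyl)oxy]-1,5,5-trimethylspiro[5.5]undeca-1,10-dien-9-one
Product: 17 (3S,4S,6S)-4-bromo-3-[(tert-butyldimethylsilyl)oxy]-1,5,5-trimethylspiro[5.5]undeca-1,9-dien-9-yl trifluoromethanesulfonate, via lithium enolate 16 (not isolated)
Conditions: LiBH(s-Bu)3, THF, −78 °C; then PhNTf2, −78 → 0 °C; aq. NH4Cl
Reagents that add atoms: N-phenylbis(trifluoromethanesulfonimide) (O=S(=O)(N(c1ccccc1)S(=O)(=O)C(F)(F)F)C(F)(F)F)
Why: Conjugate reduction with enolate triflation: hydride adds to the beta carbon C11 of the remaining enone and the C9=C10 enolate, formed regiospecifically, is trapped on oxygen, which fixes the ring B double bond on the arm that lies on the ring A face of C4–Br.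

**Step 12**
Reactants: 17 (3S,4S,6S)-4-bromo-3-[(tert-butyldimethylsilyl)oxy]-1,5,5-trimethylspiro[5.5]undeca-1,9-dien-9-yl trifluoromethanesulfonate
Product: 18 tert-butyl{[(3S,4S,6S)-4-bromo-1,5,5,9-tetramethylspiro[5.5]undeca-1,9-dien-3-yl]oxy}dimethylsilane
Conditions: MeZnCl, Pd(PPh3)4 (cat.), THF, rt
Reagents that add atoms: methylzinc chloride (C[Zn]Cl)
Why: Negishi coupling replaces the triflate by methyl to give the trisubstituted C9=C10 alkene; the neopentyl-type secondary bromide should not undergo oxidative addition to zerovalent palladium under these mild conditions.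

**Step 13**
Reactants: 18 tert-butyl{[(3S,4S,6S)-4-bromo-1,5,5,9-tetramethylspiro[5.5]undeca-1,9-dien-3-yl]oxy}dimethylsilane
Product: 19 tert-butyl{[(3S,4S,6S,9S,10S)-4,10-dibromo-9-chloro-1,5,5,9-tetramethylspiro[5.5]undec-1-en-3-yl]oxy}dimethylsilane
Conditions: Bu4NBrCl2, CH2Cl2, −78 °C
Reagents that add atoms: tetrabutylammonium dichlorobromate (CCCC[N+](CCCC)(CCCC)CCCC.[Cl-].ClBr)
Why: Anti-addition of BrCl: Br+ should attack the ring B alkene on the face away from C1 (pseudo-axial on ring B, its methyl group lying over that ring) and chloride should open the bromonium at the tertiary C9 from the other face, giving C10–Br cis to C5 and C9–Cl trans to it; the ring A alkene is shielded by the quaternary C6 and deactivated by the allylic silyloxy and homoallylic bromo groups.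

**Step 14**
Reactants: 19 tert-butyl{[(3S,4S,6S,9S,10S)-4,10-dibromo-9-chloro-1,5,5,9-tetramethylspiro[5.5]undec-1-en-3-yl]oxy}dimethylsilane
Product: 20 (3S,4S,6S,9S,10S)-4,10-dibromo-9-chloro-1,5,5,9-tetramethylspiro[5.5]undec-1-en-3-ol
Conditions: HF·pyridine, THF, 0 °C → rt
Reagents that add atoms: none
Why: Fluoride in a buffered acidic medium removes the silyl ether without forming the alkoxide, so neither the trans-bromohydrin nor the tertiary chloride should be lost.

**Compound list**

1 | (4-bromophenoxy)(tert-butyl)dimethylsilane | CC(C)(C)[Si](C)(C)Oc1ccc(Br)cc1 | starting material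
2 | 2,2-dimethylcyclopentan-1-one | CC1(C)CCCC1=O | starting material
3 | [4-(tert-butyldimethylsilyloxy)phenyl]lithium | [Li]c1ccc(O[Si](C)(C)C(C)(C)C)cc1 | intermediate
4 | 1-[4-(tert-butyldimethylsilyloxy)phenyl]-2,2-dimethylcyclopentan-1-ol (racemate) | CC1(C)CCCC1(O)c1ccc(O[Si](C)(C)C(C)(C)C)cc1 | intermediate
5 | 4-(1-hydroxy-2,2-dimethylcyclopentyl)phenol (racemate) | CC1(C)CCCC1(O)c1ccc(O)cc1 | intermediate
6 | acetoxy(phenyl)iodanyl ether of phenol 5 (aryloxyiodane) | CC(=O)OI(Oc1ccc(cc1)C1(O)CCCC1(C)C)c1ccccc1 | intermediate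
7 | 5,5-dimethylspiro[5.5]undeca-7,10-diene-1,9-dione | CC1(C)CCCC(=O)C12C=CC(=O)C=C2 | intermediate
8 | 5,5-dimethylspiro[5.5]undeca-2,7,10-triene-1,9-dione | CC1(C)CC=CC(=O)C12C=CC(=O)C=C2 | intermediate
9 | potassium 5,5-dimethyl-9-oxospiro[5.5]undeca-1,3,7,10-tetraen-1-olate | CC1(C)C=CC=C([O-])C12C=CC(=O)C=C2.[K+] | intermediate
10 | 5,5-dimethyl-9-oxospiro[5.5]undeca-1,3,7,10-tetraen-1-yl trifluoromethanesulfonate | CC1(C)C=CC=C(OS(=O)(=O)C(F)(F)F)C12C=CC(=O)C=C2 | intermediate
11 | 1,5,5-trimethylspiro[5.5]undeca-1,3,7,10-tetraen-9-one | CC1=CC=CC(C)(C)C12C=CC(=O)C=C2 | intermediate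
12 | rac-(3S,4S)-4-bromo-3-hydroxy-1,5,5-trimethylspiro[5.5]undeca-1,7,10-trien-9-one (both enantiomers written) | CC1=C[C@H](O)[C@@H](Br)C(C)(C)C12C=CC(=O)C=C2.CC1=C[C@@H](O)[C@H](Br)C(C)(C)C12C=CC(=O)C=C2 | intermediate
13 | (3S,4S)-4-bromo-3-hydroxy-1,5,5-trimethylspiro[5.5]undeca-1,7,10-trien-9-one | CC1=C[C@H](O)[C@@H](Br)C(C)(C)C12C=CC(=O)C=C2 | intermediate
14 | (3S,4S)-4-bromo-3-[(tert-butyldimethylsilyl)oxy]-1,5,5-trimethylspiro[5.5]undeca-1,7,10-trien-9-one | CC1=C[C@H](O[Si](C)(C)C(C)(C)C)[C@@H](Br)C(C)(C)C12C=CC(=O)C=C2 | intermediate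
15 | (3S,4S,6S)-4-bromo-3-[(tert-butyldimethylsilyl)oxy]-1,5,5-trimethylspiro[5.5]undeca-1,10-dien-9-one | CC1=C[C@H](O[Si](C)(C)C(C)(C)C)[C@@H](Br)C(C)(C)[C@]12CCC(=O)C=C2 | intermediate
16 | lithium (3S,4S,6S)-4-bromo-3-[(tert-butyldimethylsilyl)oxy]-1,5,5-trimethylspiro[5.5]undeca-1,9-dien-9-olate | CC1=C[C@H](O[Si](C)(C)C(C)(C)C)[C@@H](Br)C(C)(C)[C@]12CCC([O-])=CC2.[Li+] | intermediate
17 | (3S,4S,6S)-4-bromo-3-[(tert-butyldimethylsilyl)oxy]-1,5,5-trimethylspiro[5.5]undeca-1,9-dien-9-yl trifluoromethanesulfonate | CC1=C[C@H](O[Si](C)(C)C(C)(C)C)[C@@H](Br)C(C)(C)[C@]12CCC(OS(=O)(=O)C(F)(F)F)=CC2 | intermediate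
18 | tert-butyl{[(3S,4S,6S)-4-bromo-1,5,5,9-tetramethylspiro[5.5]undeca-1,9-dien-3-yl]oxy}dimethylsilane | CC1=C[C@H](O[Si](C)(C)C(C)(C)C)[C@@H](Br)C(C)(C)[C@]12CCC(C)=CC2 | intermediate
19 | tert-butyl{[(3S,4S,6S,9S,10S)-4,10-dibromo-9-chloro-1,5,5,9-tetramethylspiro[5.5]undec-1-en-3-yl]oxy}dimethylsilane | CC1=C[C@H](O[Si](C)(C)C(C)(C)C)[C@@H](Br)C(C)(C)[C@]12CC[C@](C)(Cl)[C@@H](Br)C2 | intermediate
20 | (3S,4S,6S,9S,10S)-4,10-dibromo-9-chloro-1,5,5,9-tetramethylspiro[5.5]undec-1-en-3-ol | CC1=C[C@H](O)[C@@H](Br)C(C)(C)[C@]12CC[C@](C)(Cl)[C@@H](Br)C2 | target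

**Step count and risks**

Total step count: 14. Longest linear sequence: 14 steps (from 1 and 2 to 20).

Steps most likely to fail:

1. Step 3. The phenoxenium ion may be captured by solvent or acetate, may fragment, or the methylene carbon C2 may migrate in place of C5. The fallback sets out from 2 and comes back at 8; it keeps the ring enlargement but triggers it with a bromonium ion on an alkene. The vinyllithium made from 8-bromo-1,4-dioxaspiro[4.5]dec-7-ene and t-BuLi adds to 2 to give 1-(1,4-dioxaspiro[4.5]dec-7-en-8-yl)-2,2-dimethylcyclopentan-1-ol F1. NBS in CH2Cl2/i-PrOH should induce the halonium semipinacol ring expansion to 7-bromo-5,5-dimethylspiro[5.5]undecane-1,9-dione 9-(ethylene ketal) F2. Bu3SnH with AIBN removes the bromine to give 5,5-dimethylspiro[5.5]undecane-1,9-dione 9-(ethylene ketal) F3, and aqueous HCl in acetone frees 5,5-dimethylspiro[5.5]undecane-1,9-dione F4. IBX in excess then dehydrogenates ring B twice and ring A once to give 8.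

2. Step 10. The catalyst may discriminate poorly between the two diastereotopic dienone arms, or both arms may be reduced. The fallback sets out from 14 and comes back at 17; it replaces the group-selective reduction by a group-selective deprotonation. Hydrogenation of both dienone double bonds with RhCl(PPh3)3 and H2 gives (3S,4S)-4-bromo-3-[(tert-butyldimethylsilyl)oxy]-1,5,5-trimethylspiro[5.5]undec-1-en-9-one F5. Deprotonation at C10 with lithium bis[(R)-1-phenylethyl]amide and LiCl in THF at −78 °C, followed by PhNTf2, gives 17 directly; the antipodal amide is used if the sense is opposite.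

3. Step 13. Br+ may attack the ring A alkene, or chloride capture on the hindered ring B face may be slow enough for elimination or the wrong regiochemistry to compete. The fallback sets out from 18 and comes back at 19; it separates bromonium capture from chloride delivery. NBS in aqueous acetone gives the bromohydrin (3S,4S,6S,9S,10S)-4,10-dibromo-3-[(tert-butyldimethylsilyl)oxy]-1,5,5,9-tetramethylspiro[5.5]undec-1-en-9-ol F6, water being a small nucleophile present in excess. SOCl2 in CH2Cl2 at −20 °C then ionises the tertiary alcohol with anchimeric assistance of the anti bromine, and chloride reopens the bromonium at C9 with overall retention to give 19.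

**Further compounds**

F1 | step 3 | 1-(1,4-dioxaspiro[4.5]dec-7-en-8-yl)-2,2-dimethylcyclopentan-1-ol | CC1(C)CCCC1(O)C1=CCC2(CC1)OCCO2
F2 | step 3 | 7-bromo-5,5-dimethylspiro[5.5]undecane-1,9-dione 9-(ethylene ketal) | CC1(C)CCCC(=O)C12C(Br)CC3(CC2)OCCO3
F3 | step 3 | 5,5-dimethylspiro[5.5]undecane-1,9-dione 9-(ethylene ketal) | CC1(C)CCCC(=O)C12CCC3(CC2)OCCO3
F4 | step 3 | 5,5-dimethylspiro[5.5]undecane-1,9-dione | CC1(C)CCCC(=O)C12CCC(=O)CC2
F5 | step 10 | (3S,4S)-4-bromo-3-[(tert-butyldimethylsilyl)oxy]-1,5,5-trimethylspiro[5.5]undec-1-en-9-one | CC1=C[C@H](O[Si](C)(C)C(C)(C)C)[C@@H](Br)C(C)(C)C12CCC(=O)CC2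
F6 | step 13 | (3S,4S,6S,9S,10S)-4,10-dibromo-3-[(tert-butyldimethylsilyl)oxy]-1,5,5,9-tetramethylspiro[5.5]undec-1-en-9-ol | CC1=C[C@H](O[Si](C)(C)C(C)(C)C)[C@@H](Br)C(C)(C)[C@]12CC[C@](C)(O)[C@@H](Br)C2
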